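I had 4 questions to answer about one closed flask in which J and Z join one to one into E, with Z, the limiting reagent, charged at 0.266 M, less than the 0.28 M of J.

| setting | south | flask |
|---|---|---|
| J | 0.28 M | 0.28 M |
| Z | 0.266 M | 0.266 M |
| remark | the very flask that is asked about, followed so far |  |
| time |  | 8.0 d |

- midnight: change nothing and wait 2.5 d more
- summer: at 8.0 d add Z, 50.0 % of the amount charged, then wait 2.5 d
- autumn: at 8.0 d add J, 50.0 % of the amount charged, then wait 2.5 d

- additions leave the volume as it is
- a reading or a percentage of E counts all its forms, free or not

- E, in percent of the J first charged, at 8.0 d
- the option that brings most further E ("none" if no option brings more than 2 percentage points) (midnight / summer / autumn / none)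
- E present, in percent of the J first charged, after summer
- E present, in percent of the J first charged, after autumn

- south (time / d: E / %): 0.417: 65.9; 1.25: 74.3; 2.50: 75.1; 4.00: 74.9; 5.00: 74.5; 6.00: 74.5

(each reading ± 0.5 percentage points)

I read this table row by row with the turnover count: the logarithm of the ratio of free J to free Z, each as a share of its own charge, divided by the surplus of J as a fraction of the J charged, 0.0500; for a one-to-one pair whose rate goes with the product of the two, this count grows evenly with time as long as nothing returns. The first row, with E taken as the pair used, gives 2.15, so the flask ran at 5.14 d⁻¹, its turnover pace. At that pace the second row should have shown a count of 6.43, or 83.9 % of E, but it read 74.3 %, less than that. The later rows go from 75.1 % to 74.5 %, a change near the scatter, so I took about 74.5 % for the flask at 8.0 d and expected nothing from waiting.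

The rows cannot say whether the missing part stood free or had gone elsewhere, and I reckoned the second case, with no return. The count at 8.0 d is then 41.2, which puts the pair used at 94.3 % of the J charged, below the 95.0 % that the charge of Z allows. By this reckoning autumn could gain at most 0.69 percentage points, the Z still free, while summer could gain at most 5.7 points, the J still free. So I expected summer to be the better of the two, its gain possibly on either side of 2 points.

The forecast, holding that “The approach looks like a second-order reaction relaxing to equilibrium, not a stall”, gave 74.6 % now, 88 % after summer and 85.4 % after autumn, and chose summer. Its gain for summer, 14 points, is more than my ceiling.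

    J + Z → E (k = 1.10 M⁻¹ h⁻¹)
    J + Z → X, rate k2*[J] as long as [Z] is above zero (k = 0.0190 h⁻¹)
    J + E → G (k = 0.0320 M⁻¹ h⁻¹)
    L ⇌ E, rate k4*(cs4 - [E]) while solid is left; crystals form when [E] > cs4 (solubility = 0.0940 M, k = 3.00 h⁻¹)

The flask gave 74.5 % at 8.0 d, and the best option was none: summer ended at 75.9 %, a gain of 1.4 points, and autumn at 65.9 %, a change of −8.5 points. At 8.00 d the flask held 1.70 % of its J free, less than the 5.70 % that the count had left, and 0 % of its Z. Scaled to the 1.1 M of Z in the first neighbour flask, the pace gives 162 turnovers by 8.0 d, and that flask held 0 % of its J free, with E at 97.7 %.

(The readings come from a simulation for an exercise.)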